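## Analysis of the target

Pebrellin 14 is 5,6-dihydroxy-7,8,3',4'-tetramethoxyflavone. It is a 2-aryl-4H-chromen-4-one in which ring A (the benzo ring) carries a substituent on every carbon, ring C is the pyranone, and ring B is a 3,4-dimethoxyphenyl group on C2. The molecule is flat and achiral, so every selectivity question is one of regiochemistry. The sensitive parts are the 5,6-dihydroxy unit, which is oxidised easily in basic aerobic media, and the pyranone, which hot strong acid can open and reclose so that a different ring-A oxygen ends up as O1. The difficulty lies in ring A, which has five oxygens in a row plus the acyl carbon C4a: two hydroxyls must be kept apart from four methyl ethers, and the two oxygens flanking C4a, O5 and O1, differ only in their outer neighbours. A cyclodehydration of a diketone with free hydroxyls on both C5 and C8a can therefore close ring C through either oxygen and give a constitutional isomer of 14. The strategy rests on C8a, which sits between C8 with its methoxy group and C4a: if C8a enters as a C–Br carbon while O5 and O6 are acetals, O1 can only come from the enol oxygen on C2, and forming O1–C8a under copper catalysis closes ring C in one sense only.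

## Retrosynthetic reasoning

**14 ⇒ 13 (two O–CH2 acetal bonds).** The last operation only releases O5 and O6. Both are methoxymethyl ethers in 13 because this group survives organolithium reagents, amide bases and hot carbonate, directs ortho-lithiation better than a methyl ether, and leaves under acid mild enough to spare the four methyl ethers. The forward step must cleave two acetals without opening ring C.

**13 ⇒ 12 (O1–C8a).** Ring C is opened at the aryl–oxygen bond and not at O1–C2. Cutting O1–C2 would lead back to a C8a phenol, and so to a ring A with oxygen on both carbons next to C4a, where closure can take the wrong oxygen. Cutting O1–C8a leads to bromide 12, in which C8a is the electrophile and O5 is an ether, so only one mode of closure exists. The gain is that the position of one halogen fixes the regiochemistry. The forward reaction has to join an enol oxygen to a hindered, electron-rich aryl carbon, which calls for copper catalysis.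

**12 ⇒ 9 + 10 (C2–C3).** The diketone is cut between the methylene carbon and the ring-B carbonyl, giving methyl ketone 9, used as its lithium enolate 11, and acid chloride 10. This is the convergent cut, since ring B arrives whole. The forward reaction must acylate at carbon and stop after one acylation.

**9 ⇒ 8 (C8a–Br).** Removing the bromine gives 8, in which C8a–H is the only hydrogen left on the ring. The halogenation then needs no regiocontrol, only chemoselectivity for the ring over the acetyl methyl group. It is placed before the diketone stage because the C3 methylene of 12 would itself be halogenated.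

**8 ⇒ 5 + 6 (C4a–C4).** The aryl–carbonyl bond is cut to aryllithium 7 and the acetyl donor 6. This is the only regiochemical decision on ring A. Compound 5 has two adjacent C–H bonds, one beside a methoxymethyl ether and one beside a methyl ether, and deprotonation is expected beside the better coordinating acetal oxygen, at the carbon that must become C4a. A Friedel–Crafts acylation would neither tell the two sites apart nor tolerate the acetals.

**5 ⇒ 3 + 4, and 3 ⇒ 1.** Removing the two acetal groups, which come from 4, gives catechol 3. Replacing its O5 by a formyl group, the reverse of a Dakin oxidation through formate 2, leads to aldehyde 1. Compound 1 already holds O6 as the free phenol and O7 and O8 as methyl ethers in the right order, so the methyl ethers of the target never have to be set by selective alkylation.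

## Alternatives that were turned down

Alternative 1: ring A by cycloaddition of a silyloxyfuran.
- Disconnection: ring A is cut at C5–C6 and C4a–C8a into two pieces. One is tert-butyl[(3,4-dimethoxyfuran-2-yl)oxy]dimethylsilane A2, which supplies C6, C7, C8 and C8a with their oxygens. The other is 1-bromo-5-(3,4-dimethoxyphenyl)penta-1,4-diyn-3-one A3, whose bromoalkyne supplies C5 and C4a and which already carries C4, C3, C2 and ring B.
- Forward key step: [4+2] addition of A2 across the bromoalkyne of A3, then opening of the oxygen bridge at the silyloxy-bearing bridgehead, to give the hexasubstituted phenol 1-[2-bromo-6-(tert-butyldimethylsilyloxy)-3-hydroxy-4,5-dimethoxyphenyl]-3-(3,4-dimethoxyphenyl)prop-2-yn-1-one A1.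
- For: it is the more convergent plan. All six ring-A substituents are set in one metal-free operation, the oxygen on C8a (a silyl ether) and O6 (a free hydroxyl) are told apart, and the ynone is ready for closure of ring C.
- Against: C5 arrives as C–Br, so a hydroxylation of a doubly ortho-substituted bromide next to a carbonyl is still needed. The hard C–O coupling is only moved, and becomes intermolecular. A2 is hydrolytically labile. A3 is a doubly activated acceptor with two competing alkynes, and the furan may add in a stepwise vinylogous Michael sense without closing the ring. Closure of ring C from the ynone also faces six-membered against five-membered (aurone-type) attack.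
- Comparison: A2 and A3 each need several steps, and at least three more follow A1, so the sequence should be longer than seven steps. The chosen route gives up this convergence. In its place it takes three ring-A oxygens and a formyl group that becomes the fourth from commercial 1, and it uses the halogen at the one carbon where oxygen is delivered intramolecularly.

Alternative 2: ring A from a squarate by thermal ring expansion.
- Disconnection: ring A is opened at C5–C6 back to 4-[(Z)-2-ethoxyvinyl]-2,3-dimethoxy-4-(methoxymethoxy)cyclobut-2-en-1-one A5. This would be made from dimethyl squarate A6 by addition of the ethoxyvinyl side chain to one carbonyl group and protection of the resulting tertiary alcohol.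
- Forward key step: heating A5 in an inert aromatic solvent opens the four-membered ring, the resulting ketene closes by six-electron electrocyclisation, and tautomerisation gives 2-ethoxy-5,6-dimethoxy-4-(methoxymethoxy)phenol A4.
- For: the substitution pattern is unambiguous and the step needs no catalyst. The lone C–H of A4 (the future C4a) lies between two alkoxy groups, a good site for later lithiation and acylation. O1 and O5 end up differently protected, so this plan is as strong as the chosen one on the regiochemistry of ring C, and A6 is a cheap four-carbon source.
- Against: O5 emerges as an ethyl ether, so the end game needs a chelation-assisted dealkylation beside four methyl ethers, one more selective step. A4 contains neither the C4–C2 chain nor ring B, so acylation, chain extension, ring C closure and several protecting-group operations still follow.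
- Comparison: counted from A6, the sequence should come to about ten steps against seven. The chosen route reaches the same certainty about O1 with a bromine atom, and carries only one kind of protecting group, removed in a single step.

Alternative 3: ring A by double Claisen condensation onto an ascorbate-derived butenolide.
- Disconnection: ring A is cut at C4a–C5 and C4a–C8a into 1-(3,4-dimethoxyphenyl)butane-1,3-dione A9 and methyl (2S)-3,4-dimethoxy-5-oxo-2,5-dihydrofuran-2-carboxylate A8. The latter would be derived from L-ascorbic acid A10 by O-methylation of the enediol and oxidative shortening of the side chain to the ester.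
- Forward key step: the dianion of A9 attacks the ester carbonyl of A8 (C5) with its terminal carbon and then the lactone carbonyl (C8a). Enolisation aromatises the ring to 1-(3,4-dimethoxyphenyl)-3-(2,3,6-trihydroxy-4,5-dimethoxyphenyl)propane-1,3-dione A7.
- For: it is by far the shortest plan, with no protecting group and no transition metal, and A10 is a cheap source that already holds the oxygens of C6, C7 and C8. On step economy it beats the chosen route.
- Against, at the key step: the ring hydrogen of A8 is alpha to the ester and gamma to the butenolide carbonyl, so the dianion is likely to be quenched by proton transfer. The methoxy-bearing carbon beta to the lactone carbonyl can undergo addition–elimination. The second condensation asks a stabilised triketone anion to attack a lactone.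
- Against, after the key step: A7 is an air-sensitive polyphenol with free hydroxyls on both C5 and C8a. Its cyclodehydration can give 14 or 2-(3,4-dimethoxyphenyl)-5,8-dihydroxy-6,7-dimethoxychromen-4-one A11, and nothing in the structure favours one.
- Comparison: the chosen route is longer, but the position of its bromine rules out by construction the closure that would lead to A11.

Key step: step 6

Assumption: ring atoms carry flavone numbering (O1, C2, C3, C4, C4a, C5 to C8, C8a) also in open-chain precursors, and 1, 4, 6 and 10 are taken as purchasable.

## Route

**Step 1**
Reactants: 1 2-hydroxy-3,4-dimethoxybenzaldehyde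
Product: 3 3,4-dimethoxybenzene-1,2-diol, via 2-hydroxy-3,4-dimethoxyphenyl formate 2 (not isolated)
Conditions: 30% aq. H2O2 (1.2 equiv), NaOH (1.1 equiv), degassed H2O/THF, 0 °C → rt, N2; then 1 M HCl to pH 4
Reagents that add atoms: hydrogen peroxide, OO
Why: Dakin oxidation: hydroperoxide adds to the aldehyde, the electron-rich aryl group with its ortho phenoxide migrates to oxygen to give formate 2, and this is saponified in the same flask. Exclusion of air protects the electron-rich catechol.

**Step 2**
Reactants: 3 3,4-dimethoxybenzene-1,2-diol; 4 chloromethyl methyl ether
Product: 5 1,2-dimethoxy-3,4-bis(methoxymethoxy)benzene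
Conditions: NaH (2.4 equiv), THF/DMF (4:1), 0 °C; then MOMCl (2.4 equiv), 0 °C → rt, Ar
Reagents that add atoms: chloromethyl methyl ether (4), COCCl
Why: Williamson-type O-alkylation of both phenoxides by the reactive alpha-chloro ether; capping the catechol at once removes its sensitivity to oxidation and installs the directing group for step 3.

**Step 3**
Reactants: 5 1,2-dimethoxy-3,4-bis(methoxymethoxy)benzene; 6 N-methoxy-N-methylacetamide
Product: 8 1-[4,5-dimethoxy-2,3-bis(methoxymethoxy)phenyl]ethan-1-one, via [4,5-dimethoxy-2,3-bis(methoxymethoxy)phenyl]lithium 7 (not isolated)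
Conditions: n-BuLi (1.2 equiv), TMEDA (1.2 equiv), THF, −20 → 0 °C; then 6 (1.5 equiv), −78 → 0 °C; H2O
Reagents that add atoms: N-methoxy-N-methylacetamide (6), CON(C)C(C)=O
Why: Directed ortho-metalation followed by Weinreb ketone synthesis: the acetal oxygen of the outer methoxymethyl ether coordinates lithium more strongly than a methyl ether, so the C–H beside it (the future C4a) is removed and not the one beside OMe. The chelated tetrahedral adduct of the Weinreb amide releases the ketone only on quench, so no tertiary alcohol is expected.

**Step 4**
Reactants: 8 1-[4,5-dimethoxy-2,3-bis(methoxymethoxy)phenyl]ethan-1-one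
Product: 9 1-[2-bromo-3,4-dimethoxy-5,6-bis(methoxymethoxy)phenyl]ethan-1-one
Conditions: NBS (1.05 equiv), MeCN, 0 °C → rt, dark
Reagents that add atoms: N-bromosuccinimide, O=C1CCC(=O)N1Br
Why: Electrophilic aromatic bromination at the only ring C–H left, which is ortho to the C8 methoxy and para to the C6 acetal oxygen and therefore still activated despite the neighbouring acyl group. Polyalkoxy aryl ketones and aldehydes are known to brominate ortho to the carbonyl under these neutral conditions, which avoid free HBr and so spare the acetals.

**Step 5**
Reactants: 9 1-[2-bromo-3,4-dimethoxy-5,6-bis(methoxymethoxy)phenyl]ethan-1-one; 10 3,4-dimethoxybenzoyl chloride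
Product: 12 1-[2-bromo-3,4-dimethoxy-5,6-bis(methoxymethoxy)phenyl]-3-(3,4-dimethoxyphenyl)propane-1,3-dione, via lithium 1-[2-bromo-3,4-dimethoxy-5,6-bis(methoxymethoxy)phenyl]ethenolate 11 (not isolated)
Conditions: LiHMDS (2.2 equiv), THF, −78 °C; then 10 (1.05 equiv), −78 → 0 °C; AcOH (2.5 equiv)
Reagents that add atoms: 3,4-dimethoxybenzoyl chloride (10), COc1ccc(C(=O)Cl)cc1OC
Why: Claisen-type C-acylation of a ketone lithium enolate by an acid chloride. The second equivalent of base converts the product at once into its stabilised lithium diketonate, which prevents a second acylation and pulls the reaction to the C-acylated product; the amide base does not touch the aryl bromide.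

**Step 6**
Reactants: 12 1-[2-bromo-3,4-dimethoxy-5,6-bis(methoxymethoxy)phenyl]-3-(3,4-dimethoxyphenyl)propane-1,3-dione
Product: 13 2-(3,4-dimethoxyphenyl)-7,8-dimethoxy-5,6-bis(methoxymethoxy)-4H-chromen-4-one
Conditions: CuI (10 mol %), 1,10-phenanthroline (20 mol %), Cs2CO3 (2.0 equiv), dry DMF (0.05 M), 100 °C, Ar
Reagents that add atoms: none
Why: Cs2CO3 deprotonates the diketone and the enolate oxygen binds the phenanthroline-ligated monovalent copper centre of CuI; the ortho carbonyl (C4) holds the metal beside the C8a–Br bond, oxidative addition gives a seven-membered oxa-cupracycle, and C–O reductive elimination forms O1–C8a and returns monovalent copper. The closest known reaction type is the intramolecular Ullmann-type O-arylation of 1-(2-haloaryl)-1,3-diketones to flavones. Ring C closes as a six-membered ring by ipso substitution at the aromatic carbon C8a, formally a 6-exo closure at a trigonal carbon with bromide leaving outside the new ring, and the gain of the conjugated 4-pyranone makes closure irreversible. No stereocentre is formed. The step needs O- over C-arylation of the ambident enolate: C3 or the oxygen on C4 could reach C8a only through a four-membered ring, whereas the oxygen on C2 reaches it through a six-membered one after rotation about the C3–C4 bond of the Z-enolate. It also needs O5 to stay out, and this is secured because O5 and O6 are acetals, so the position of the bromine alone decides which oxygen becomes O1. The methyl and methoxymethyl ethers are inert to carbonate in hot DMF; dilution and dry conditions hold back intermolecular arylation and retro-Claisen cleavage.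

**Step 7**
Reactants: 13 2-(3,4-dimethoxyphenyl)-7,8-dimethoxy-5,6-bis(methoxymethoxy)-4H-chromen-4-one
Product: 14 pebrellin, 2-(3,4-dimethoxyphenyl)-5,6-dihydroxy-7,8-dimethoxy-4H-chromen-4-one
Conditions: 3 M aq. HCl/MeOH (1:10), 40 °C, Ar
Reagents that add atoms: none
Why: Acid-catalysed acetal methanolysis of the two aryl methoxymethyl ethers; the one on O5 is helped by the hydrogen bond to C4=O that forms on release. Aryl methyl ethers are untouched, and the acid is far too mild to open the pyranone, so the ring-A pattern cannot scramble.

## Compound list

1 | 2-hydroxy-3,4-dimethoxybenzaldehyde | COc1ccc(C=O)c(O)c1OC | starting material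
2 | 2-hydroxy-3,4-dimethoxyphenyl formate | COc1ccc(OC=O)c(O)c1OC | intermediate (not isolated)
3 | 3,4-dimethoxybenzene-1,2-diol | COc1ccc(O)c(O)c1OC | intermediate
4 | chloromethyl methyl ether | COCCl | starting material
5 | 1,2-dimethoxy-3,4-bis(methoxymethoxy)benzene | COCOc1ccc(OC)c(OC)c1OCOC | intermediate
6 | N-methoxy-N-methylacetamide | CON(C)C(C)=O | starting material
7 | [4,5-dimethoxy-2,3-bis(methoxymethoxy)phenyl]lithium | [Li]c1cc(OC)c(OC)c(OCOC)c1OCOC | intermediate (not isolated)
8 | 1-[4,5-dimethoxy-2,3-bis(methoxymethoxy)phenyl]ethan-1-one | CC(=O)c1cc(OC)c(OC)c(OCOC)c1OCOC | intermediate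
9 | 1-[2-bromo-3,4-dimethoxy-5,6-bis(methoxymethoxy)phenyl]ethan-1-one | CC(=O)c1c(Br)c(OC)c(OC)c(OCOC)c1OCOC | intermediate
10 | 3,4-dimethoxybenzoyl chloride | COc1ccc(C(=O)Cl)cc1OC | starting material
11 | lithium 1-[2-bromo-3,4-dimethoxy-5,6-bis(methoxymethoxy)phenyl]ethenolate | [Li]OC(=C)c1c(Br)c(OC)c(OC)c(OCOC)c1OCOC | intermediate (not isolated)
12 | 1-[2-bromo-3,4-dimethoxy-5,6-bis(methoxymethoxy)phenyl]-3-(3,4-dimethoxyphenyl)propane-1,3-dione | COCOc1c(OCOC)c(OC)c(OC)c(Br)c1C(=O)CC(=O)c1ccc(OC)c(OC)c1 | intermediate
13 | 2-(3,4-dimethoxyphenyl)-7,8-dimethoxy-5,6-bis(methoxymethoxy)-4H-chromen-4-one | COCOc1c(OCOC)c(OC)c(OC)c2oc(-c3ccc(OC)c(OC)c3)cc(=O)c12 | intermediate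
14 | pebrellin, 2-(3,4-dimethoxyphenyl)-5,6-dihydroxy-7,8-dimethoxy-4H-chromen-4-one | COc1ccc(-c2cc(=O)c3c(O)c(O)c(OC)c(OC)c3o2)cc1OC | target

## Step count and risk

Total: 7 steps. Longest linear sequence: 7 steps (1 to 14); acid chloride 10 enters at step 5.

**Step 6 (key step).** The C8a–Br bond is flanked by OMe and the acyl group on an electron-rich ring, so its activation may be slow. Retro-Claisen cleavage of the diketone by carbonate and trace water, protodebromination, or sequestration of copper as an O,O-diketonate chelate could then overtake ring closure. The fallback sets out from 9 and returns at 13; it puts the oxygen on C8a first and closes ring C at O1–C2. Miyaura borylation of 9 (B2pin2, PdCl2(dppf), KOAc, dioxane, 90 °C) should give 1-[3,4-dimethoxy-5,6-bis(methoxymethoxy)-2-(4,4,5,5-tetramethyl-1,3,2-dioxaborolan-2-yl)phenyl]ethan-1-one F1. Oxidation of its C–B bond with NaBO3·4H2O in THF/H2O should give 1-[2-hydroxy-3,4-dimethoxy-5,6-bis(methoxymethoxy)phenyl]ethan-1-one F2. Treating F2 with LiHMDS (3 equiv) and then 10 should give, by C-acylation of the dianion, 1-(3,4-dimethoxyphenyl)-3-[2-hydroxy-3,4-dimethoxy-5,6-bis(methoxymethoxy)phenyl]propane-1,3-dione F3. Cyclodehydration of F3 (cat. p-TsOH, dry toluene, molecular sieves, rt) should give 13. O5 is still an acetal while the C8a hydroxyl is free, so the regiochemical lock is kept, and the dry medium offers no nucleophile to carry off a methoxymethyl group before closure. Any acetal lost after ring closure converges on 14 in step 7.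

**Step 4.** Bromination may occur at the acetyl methyl group through the enol, the acetal ortho to the carbonyl may be lost to traces of HBr, and the acyl group slows attack on the ring. The fallback sets out from 8 and returns at 9; it takes the carbonyl away for the halogenation. NaBH4 in MeOH should reduce 8 to racemic 1-[4,5-dimethoxy-2,3-bis(methoxymethoxy)phenyl]ethan-1-ol F4. The ring of F4, now free of the acyl group and of an enolisable ketone, should be brominated by NBS in MeCN at 0 °C at its only C–H, giving racemic 1-[2-bromo-3,4-dimethoxy-5,6-bis(methoxymethoxy)phenyl]ethan-1-ol F5. Dess–Martin periodinane (CH2Cl2, NaHCO3 buffer) should then return ketone 9.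

**Step 5.** O-acylation of the enolate, a second acylation at C3, or consumption of the acid chloride by the excess amide base may lower the conversion. The fallback sets out from 9 and returns at 12; it replaces the acylation by aldol addition and oxidation. Enolate 11, made from 9 with LDA in THF at −78 °C, should add to 3,4-dimethoxybenzaldehyde to give racemic 1-[2-bromo-3,4-dimethoxy-5,6-bis(methoxymethoxy)phenyl]-3-(3,4-dimethoxyphenyl)-3-hydroxypropan-1-one F6. Dess–Martin periodinane should oxidise F6 to 12.

**Step 3.** Proton transfer from the acetyl methyl group of 6 to the aryllithium would return 5; incomplete regiocontrol in the lithiation is the smaller risk. The fallback sets out from 5 and returns at 8; it uses an electrophile that cannot be enolised. Aryllithium 7, generated from 5 as in step 3, is quenched with CO2 to give 4,5-dimethoxy-2,3-bis(methoxymethoxy)benzoic acid F7, isolated cold at pH 4 to 5 to spare the acetals. MeLi (2.2 equiv, THF, 0 °C, then TMSCl and aqueous work-up) should convert F7 through its lithium carboxylate into methyl ketone 8.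

## Further compounds

F1 | step 6 | 1-[3,4-dimethoxy-5,6-bis(methoxymethoxy)-2-(4,4,5,5-tetramethyl-1,3,2-dioxaborolan-2-yl)phenyl]ethan-1-one | CC(=O)c1c(B2OC(C)(C)C(C)(C)O2)c(OC)c(OC)c(OCOC)c1OCOC
F2 | step 6 | 1-[2-hydroxy-3,4-dimethoxy-5,6-bis(methoxymethoxy)phenyl]ethan-1-one | CC(=O)c1c(O)c(OC)c(OC)c(OCOC)c1OCOC
F3 | step 6 | 1-(3,4-dimethoxyphenyl)-3-[2-hydroxy-3,4-dimethoxy-5,6-bis(methoxymethoxy)phenyl]propane-1,3-dione | COCOc1c(OCOC)c(OC)c(OC)c(O)c1C(=O)CC(=O)c1ccc(OC)c(OC)c1
F4 | step 4 | 1-[4,5-dimethoxy-2,3-bis(methoxymethoxy)phenyl]ethan-1-ol (racemic) | CC(O)c1cc(OC)c(OC)c(OCOC)c1OCOC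
F5 | step 4 | 1-[2-bromo-3,4-dimethoxy-5,6-bis(methoxymethoxy)phenyl]ethan-1-ol (racemic) | CC(O)c1c(Br)c(OC)c(OC)c(OCOC)c1OCOC
F6 | step 5 | 1-[2-bromo-3,4-dimethoxy-5,6-bis(methoxymethoxy)phenyl]-3-(3,4-dimethoxyphenyl)-3-hydroxypropan-1-one (racemic) | COCOc1c(OCOC)c(OC)c(OC)c(Br)c1C(=O)CC(O)c1ccc(OC)c(OC)c1
F7 | step 3 | 4,5-dimethoxy-2,3-bis(methoxymethoxy)benzoic acid | OC(=O)c1cc(OC)c(OC)c(OCOC)c1OCOC
A1 | alternative 1 | 1-[2-bromo-6-(tert-butyldimethylsilyloxy)-3-hydroxy-4,5-dimethoxyphenyl]-3-(3,4-dimethoxyphenyl)prop-2-yn-1-one | COc1ccc(C#CC(=O)c2c(Br)c(O)c(OC)c(OC)c2O[Si](C)(C)C(C)(C)C)cc1OC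
A2 | alternative 1 | tert-butyl[(3,4-dimethoxyfuran-2-yl)oxy]dimethylsilane | COc1coc(O[Si](C)(C)C(C)(C)C)c1OC
A3 | alternative 1 | 1-bromo-5-(3,4-dimethoxyphenyl)penta-1,4-diyn-3-one | BrC#CC(=O)C#Cc1ccc(OC)c(OC)c1
A4 | alternative 2 | 2-ethoxy-5,6-dimethoxy-4-(methoxymethoxy)phenol | CCOc1cc(OCOC)c(OC)c(OC)c1O
A5 | alternative 2 | 4-[(Z)-2-ethoxyvinyl]-2,3-dimethoxy-4-(methoxymethoxy)cyclobut-2-en-1-one (racemic) | CCO/C=C\C1(OCOC)C(OC)=C(OC)C1=O
A6 | alternative 2 | dimethyl squarate, 3,4-dimethoxycyclobut-3-ene-1,2-dione | COC1=C(OC)C(=O)C1=O
A7 | alternative 3 | 1-(3,4-dimethoxyphenyl)-3-(2,3,6-trihydroxy-4,5-dimethoxyphenyl)propane-1,3-dione | COc1ccc(C(=O)CC(=O)c2c(O)c(O)c(OC)c(OC)c2O)cc1OC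
A8 | alternative 3 | methyl (2S)-3,4-dimethoxy-5-oxo-2,5-dihydrofuran-2-carboxylate | COC(=O)[C@@H]1C(=C(C(=O)O1)OC)OC
A9 | alternative 3 | 1-(3,4-dimethoxyphenyl)butane-1,3-dione | CC(=O)CC(=O)c1ccc(OC)c(OC)c1
A10 | alternative 3 | L-ascorbic acid | C([C@@H]([C@@H]1C(=C(C(=O)O1)O)O)O)O
A11 | alternative 3 | 2-(3,4-dimethoxyphenyl)-5,8-dihydroxy-6,7-dimethoxychromen-4-one | COc1ccc(-c2cc(=O)c3c(O)c(OC)c(OC)c(O)c3o2)cc1OC
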